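The numbers in the tables come from a simulation from invented constants; scatter was added.

1. The product, monomer in chains, does not stay: in the midnight run it reads 27.9% at 2.00 min but 13.9% at 3.00 min. You have these flasks and readings, and these questions:

| setting | summer | midnight | alder | cedar | birch | oak | ash |
|---|---|---|---|---|---|---|---|
| free monomer | 0.047 M | 0.19 M | 0.060 M | 0.10 M | 0.15 M | 0.25 M | 0.30 M |
| initiator | 0.2 mol% | 0.2 mol% | 0.2 mol% | 0.2 mol% | 0.2 mol% | 0.2 mol% | 0.2 mol% |
| remark | run made earlier | run made earlier |  |  |  |  |  |
| time |  |  | 4.0 min | 4.0 min | 4.0 min | 4.0 min | 4.0 min |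

| run | time / min | monomer in chains / % |
|---|---|---|
| summer | 0.250 | 1.7 |
| summer | 0.667 | 0.9 |
| summer | 1.33 | 4.0 |
| summer | 2.00 | 6.2 |
| summer | 3.00 | 8.2 |
| midnight | 0.250 | 3.5 |
| midnight | 0.667 | 14.7 |
| midnight | 1.33 | 27.3 |
| midnight | 2.00 | 27.9 |
| midnight | 3.00 | 13.9 |

(standard deviation of a reading: 1 percentage point)

- the numbers in the tables scatter with a standard deviation of 1 percentage point
- "hardly changes" means that all values lie within two and a half points (for a concentration: within two and a half percent of the largest)

- [monomer in chains] at the end for alder, cedar, birch, oak, ash, in this order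
- the shape of the row from first to last (falls, then rises / hardly changes / falls all the way / rises, then falls / rises all the way)

2. My bench rule: a flask repeats midnight on a clock that runs in proportion to the charge c. Its peak then reads y_p = 27.9%, the highest midnight reading, at t_p = 2.00 min × 0.19 M / c. The summer run warns you: it reads 8.2% at 3.00 min, which the rule maps to 0.742 min of midnight, where midnight reads about 14.7%. Summer reads less than that, so the clock is too fast at summer's charge.

3. The rule has a flask past its peak at the end, t_p < 4.0 min, when c exceeds the border c_b = 0.0950 M. Alder lies below it, and cedar sits on it, at a ratio of 1.05. I expect both at the end to stand near their peaks or still short of them, so the row should rise there.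

4. Above the border, reckon the remainder of the peak, not what has left it. I take the loss as first order, with the fade time h, the time in which the reading drops by a factor of two, read from midnight's last interval: h = 0.995 min. Dividing y_p by two for each h after t_p and multiplying by c gives birch 0.0151 M, oak 0.0124 M and ash 0.0125 M.

5. The forecast, “Treating the loss as second order”, gives 0.01 M, 0.028 M, 0.021 M, 0.015 M, 0.013 M, with the shape rises, then falls. For birch it stands higher than my value.

6. The flasks give alder 0.00705 M, cedar 0.0133 M, birch 0.0152 M, oak 0.0115 M and ash 0.00990 M, so the shape is rises, then falls.

    free monomer + initiator → living end + monomer in chains (k = 0.0640 M⁻¹ s⁻¹)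
    free monomer + living end → monomer in chains + living end, rate k2*[living end]*[free monomer] (k = 75.0 M⁻¹ s⁻¹)
    monomer in chains → over-reaction product (k = 0.0210 s⁻¹)

7. At 4.00 min, oak holds 4.61% in chains, with 0.658% free monomer left. Carried by h from its 26.9% at 2.00 min, oak comes to 6.68%, more than it holds. Carried the same way from 25.4%, ash comes to 6.30%, and it stands at 3.30%.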